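Pseudocyphellarin A is cut at the depside ester into a ring B phenol and a ring A acid, both derived from 3-(methoxymethoxy)-4,5-dimethylphenol (6). Everything rests on ring B, whose C3 methyl sits on the carbon flanked by the C2 and C4 oxygens and whose C1 ester carbon is attached next to the C2 oxygen, so each can be put in by oxygen-guided C–H lithiation. In one flask the resorcinol bis(methoxymethyl) ether 7 is deprotonated twice, with iodomethane and then methyl chloroformate as electrophiles, giving hexasubstituted benzoate 13. A mixed bis-acetal of 6 is formylated and carboxylated to ring A; acylation of the C4 hydroxyl and acid removal of the acetals complete the target.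

Key step: step 4

Remark on the chemistry: the target has no stereocenter; ring B is numbered C1 (CO2CH3), C2 (OH), C3 (CH3), C4 (O-acyl), C5 and C6 (CH3), and ring A C1 (acyl carbon), C2 (OH), C3 (CHO), C4 (OH), C5 and C6 (CH3); ring A is carried as a mixed bis-acetal, methoxymethyl on O4 and ethoxymethyl on O2, the ethoxymethyl ether matching methoxymethyl in lithiation and in acid hydrolysis while its O-ethyl group, next to the later acyl chloride, is a poorer substrate for chloride dealkylation than an O-methyl group; the tetrahedral adducts 19 and 22 to 24 are racemic and transient.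

Step 1
Reactants: 1 2,3-dimethylphenol; 2 chloromethyl methyl ether
Product: 3 1-(methoxymethoxy)-2,3-dimethylbenzene
Conditions: MOMCl (1.3 equiv), i-Pr2NEt (1.5 equiv), CH2Cl2, 0 °C → rt
Reagents that add atoms: chloromethyl methyl ether, COCCl
Why: Williamson-type O-alkylation of the phenol with the reactive α-chloro ether under amine base should give the methoxymethyl ether cleanly, this acetal being inert to the borylation, peroxide and organolithium conditions that follow.

Step 2
Reactants: 3 1-(methoxymethoxy)-2,3-dimethylbenzene; 4 bis(pinacolato)diboron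
Product: 6 3-(methoxymethoxy)-4,5-dimethylphenol, via 2-[3-(methoxymethoxy)-4,5-dimethylphenyl]-4,4,5,5-tetramethyl-1,3,2-dioxaborolane 5 (not isolated)
Conditions: [Ir(OMe)(cod)]2 (1.5 mol %), 4,4'-di-tert-butyl-2,2'-bipyridine (3 mol %), B2pin2 (1.0 equiv), THF, 80 °C; then NaOH (aq.), H2O2 (30 %), THF, 0 °C → rt
Reagents that add atoms: hydrogen peroxide, OO
Why: Iridium-catalysed aromatic C–H borylation is governed by sterics and should reach only C5, the one ring hydrogen of 3 with no ortho substituent, after which basic peroxide oxidation of the aryl boronate (1,2-aryl shift from boron to oxygen) turns the C–B bond into the phenol.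

Step 3
Reactants: 6 3-(methoxymethoxy)-4,5-dimethylphenol; 2 chloromethyl methyl ether
Product: 7 1,5-bis(methoxymethoxy)-2,3-dimethylbenzene
Conditions: MOMCl (1.3 equiv), i-Pr2NEt (1.5 equiv), CH2Cl2, 0 °C → rt
Reagents that add atoms: chloromethyl methyl ether, COCCl
Why: The same Williamson-type alkylation on the unhindered new phenol should give the bis-acetal, whose two ether oxygens are the directing groups of the key step.

Step 4
Reactants: 7 1,5-bis(methoxymethoxy)-2,3-dimethylbenzene; 8 iodomethane; 9 methyl chloroformate
Product: 13 methyl 2,4-bis(methoxymethoxy)-3,5,6-trimethylbenzoate, via [2,6-bis(methoxymethoxy)-3,4-dimethylphenyl]lithium 10 (not isolated), via 1,3-bis(methoxymethoxy)-2,4,5-trimethylbenzene 11 (not isolated), via [2,4-bis(methoxymethoxy)-3,5,6-trimethylphenyl]lithium 12 (not isolated)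
Conditions: n-BuLi (1.1 equiv), THF, 0 °C, 1 h; MeI (1.05 equiv), 0 °C → rt; then s-BuLi (1.5 equiv), TMEDA (1.5 equiv), −78 °C, 2 h; cannulated into ClCO2Me (3 equiv), THF, −78 °C → rt
Reagents that add atoms: iodomethane, CI; methyl chloroformate, COC(=O)Cl
Why: Each methoxymethyl ether oxygen complexes the alkyllithium and so brings the base to the adjacent ring C–H (complex-induced proximity, directed ortho-metalation); n-BuLi therefore removes the hydrogen at ring B C3, the one site held by both the C2 and C4 acetals, and lithium species 10 is methylated by iodomethane in an SN2 step to give 11. In 11 a single ring C–H remains, at C1 beside the C2 acetal, and the stronger s-BuLi/TMEDA pair should take it to give 12, which reacts with methyl chloroformate by addition–elimination. The closest known reaction type is the stepwise ortho-lithiation of resorcinol bis(methoxymethyl) ethers, first between the oxygens and then at a free ortho position, with alkyl halide and chloroformate quenches. No ring is closed and no stereocenter is formed. The step needs the right site order, ring over methyl-group metalation and a single acylation: the sequence is set by kinetic acidity (a C–H between two ether oxygens before one beside a single oxygen), metalation of a methyl group is disfavoured at low temperature in the absence of a potassium-containing superbase, and ketone formation is held back by the C2 acetal and C6 methyl around the C1 lithium centre together with inverse addition into excess chloroformate.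

Step 5
Reactants: 13 methyl 2,4-bis(methoxymethoxy)-3,5,6-trimethylbenzoate
Product: 14 methyl 2,4-dihydroxy-3,5,6-trimethylbenzoate
Conditions: HCl (conc., cat.), MeOH, 50 °C
Reagents that add atoms: none
Why: Acid-catalysed transacetalisation with the solvent should remove both methoxymethyl groups as dimethoxymethane, and the methyl ester is safe because any exchange with methanol is degenerate.

Step 6
Reactants: 6 3-(methoxymethoxy)-4,5-dimethylphenol; 15 chloromethyl ethyl ether
Product: 16 5-(ethoxymethoxy)-1-(methoxymethoxy)-2,3-dimethylbenzene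
Conditions: EtOCH2Cl (1.3 equiv), i-Pr2NEt (1.5 equiv), CH2Cl2, 0 °C → rt
Reagents that add atoms: chloromethyl ethyl ether, CCOCCl
Why: Williamson-type O-alkylation of the free phenol with the α-chloro ether should give the mixed bis-acetal, in which the ethoxymethyl ether coordinates alkyllithiums and is hydrolysed by acid in the same way as the methoxymethyl ether.

Step 7
Reactants: 16 5-(ethoxymethoxy)-1-(methoxymethoxy)-2,3-dimethylbenzene; 17 N,N-dimethylformamide
Product: 20 6-(ethoxymethoxy)-2-(methoxymethoxy)-3,4-dimethylbenzaldehyde, via [6-(ethoxymethoxy)-2-(methoxymethoxy)-3,4-dimethylphenyl]lithium 18 (not isolated), via lithium [6-(ethoxymethoxy)-2-(methoxymethoxy)-3,4-dimethylphenyl](dimethylamino)methanolate 19 (not isolated)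
Conditions: n-BuLi (1.1 equiv), THF, 0 °C, 1 h; DMF (2 equiv), 0 °C → rt; H2O
Reagents that add atoms: N,N-dimethylformamide, CN(C)C=O
Why: Directed ortho-lithiation removes the one ring hydrogen flanked by both acetal oxygens and aryllithium 18 is formylated with DMF (Bouveault aldehyde synthesis), which should stop at the aldehyde because tetrahedral adduct 19 does not collapse until the aqueous quench.

Step 8
Reactants: 20 6-(ethoxymethoxy)-2-(methoxymethoxy)-3,4-dimethylbenzaldehyde; 21 carbon dioxide
Product: 25 2-(ethoxymethoxy)-3-formyl-4-(methoxymethoxy)-5,6-dimethylbenzoic acid, via lithium [6-(ethoxymethoxy)-2-(methoxymethoxy)-3,4-dimethylphenyl](4-methylpiperazin-1-yl)methanolate 22 (not isolated), via lithium [2-(ethoxymethoxy)-3-lithio-6-(methoxymethoxy)-4,5-dimethylphenyl](4-methylpiperazin-1-yl)methanolate 23 (not isolated), via lithium 2-(ethoxymethoxy)-3-[(lithiooxy)(4-methylpiperazin-1-yl)methyl]-4-(methoxymethoxy)-5,6-dimethylbenzoate 24 (not isolated)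
Conditions: 1-methylpiperazine, n-BuLi (1.2 equiv each), THF, −20 °C, then 20; s-BuLi (2.0 equiv), TMEDA (2.0 equiv), −78 → −40 °C; CO2, −78 °C → rt; aq. HCl to pH 4, 0 °C
Reagents that add atoms: carbon dioxide, O=C=O
Why: Addition of the lithium amide converts the aldehyde into α-amino alkoxide 22, which is inert to alkyllithiums, so that s-BuLi/TMEDA can carry out an ethoxymethoxy-directed ortho-lithiation at the only ring C–H and carboxylation with CO2 should give the acid after a mild acid work-up that releases the aldehyde again (in situ aldehyde protection combined with directed ortho-metalation).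

Step 9
Reactants: 25 2-(ethoxymethoxy)-3-formyl-4-(methoxymethoxy)-5,6-dimethylbenzoic acid; 14 methyl 2,4-dihydroxy-3,5,6-trimethylbenzoate
Product: 27 methyl 4-{[2-(ethoxymethoxy)-3-formyl-4-(methoxymethoxy)-5,6-dimethylbenzoyl]oxy}-2-hydroxy-3,5,6-trimethylbenzoate, via 2-(ethoxymethoxy)-3-formyl-4-(methoxymethoxy)-5,6-dimethylbenzoyl chloride 26 (not isolated)
Conditions: 25, 1-chloro-N,N,2-trimethylprop-1-en-1-amine (1.1 equiv), CH2Cl2, 0 °C → rt; then added to 14, NaH (1.0 equiv), THF, 0 °C → rt
Reagents that add atoms: none
Why: The α-chloroenamine converts the acid into its chloride under neutral conditions that spare the acetals and the aldehyde, and the sodium phenoxide of 14 should be acylated at the C4 oxygen (nucleophilic acyl substitution, phenol ester formation through the acid chloride), since this hydroxyl para to the ester is the more acidic one while the C2 hydroxyl is locked in a hydrogen bond to the ester carbonyl.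

Step 10
Reactants: 27 methyl 4-{[2-(ethoxymethoxy)-3-formyl-4-(methoxymethoxy)-5,6-dimethylbenzoyl]oxy}-2-hydroxy-3,5,6-trimethylbenzoate
Product: 28 pseudocyphellarin A, methyl 4-[(3-formyl-2,4-dihydroxy-5,6-dimethylbenzoyl)oxy]-2-hydroxy-3,5,6-trimethylbenzoate
Conditions: 3 M HCl (aq.), THF, 45 °C
Reagents that add atoms: none
Why: Acid-catalysed hydrolysis of the aryl methoxymethyl and ethoxymethyl acetals, both next to a carbonyl group that hydrogen-bonds the freed phenol, should proceed under conditions too mild to hydrolyse the two hindered esters, and with every ring position substituted the released formaldehyde has no site for electrophilic attack.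

Compound list
1 | 2,3-dimethylphenol | Cc1cccc(O)c1C | starting material
2 | chloromethyl methyl ether | COCCl | starting material
3 | 1-(methoxymethoxy)-2,3-dimethylbenzene | COCOc1cccc(C)c1C | intermediate
4 | bis(pinacolato)diboron | CC1(C)OB(OC1(C)C)B1OC(C)(C)C(C)(C)O1 | starting material
5 | 2-[3-(methoxymethoxy)-4,5-dimethylphenyl]-4,4,5,5-tetramethyl-1,3,2-dioxaborolane | COCOc1cc(B2OC(C)(C)C(C)(C)O2)cc(C)c1C | intermediate
6 | 3-(methoxymethoxy)-4,5-dimethylphenol | COCOc1cc(O)cc(C)c1C | intermediate
7 | 1,5-bis(methoxymethoxy)-2,3-dimethylbenzene | COCOc1cc(OCOC)c(C)c(C)c1 | intermediate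
8 | iodomethane | CI | starting material
9 | methyl chloroformate | COC(=O)Cl | starting material
10 | [2,6-bis(methoxymethoxy)-3,4-dimethylphenyl]lithium | [Li]c1c(OCOC)cc(C)c(C)c1OCOC | intermediate
11 | 1,3-bis(methoxymethoxy)-2,4,5-trimethylbenzene | COCOc1cc(C)c(C)c(OCOC)c1C | intermediate
12 | [2,4-bis(methoxymethoxy)-3,5,6-trimethylphenyl]lithium | [Li]c1c(C)c(C)c(OCOC)c(C)c1OCOC | intermediate
13 | methyl 2,4-bis(methoxymethoxy)-3,5,6-trimethylbenzoate | COCOc1c(C)c(OCOC)c(C)c(C)c1C(=O)OC | intermediate
14 | methyl 2,4-dihydroxy-3,5,6-trimethylbenzoate | COC(=O)c1c(C)c(C)c(O)c(C)c1O | intermediate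
15 | chloromethyl ethyl ether | CCOCCl | starting material
16 | 5-(ethoxymethoxy)-1-(methoxymethoxy)-2,3-dimethylbenzene | CCOCOc1cc(OCOC)c(C)c(C)c1 | intermediate
17 | N,N-dimethylformamide | CN(C)C=O | starting material
18 | [6-(ethoxymethoxy)-2-(methoxymethoxy)-3,4-dimethylphenyl]lithium | [Li]c1c(OCOCC)cc(C)c(C)c1OCOC | intermediate
19 | lithium [6-(ethoxymethoxy)-2-(methoxymethoxy)-3,4-dimethylphenyl](dimethylamino)methanolate (racemic) | [Li]OC(N(C)C)c1c(OCOCC)cc(C)c(C)c1OCOC | intermediate
20 | 6-(ethoxymethoxy)-2-(methoxymethoxy)-3,4-dimethylbenzaldehyde | O=Cc1c(OCOCC)cc(C)c(C)c1OCOC | intermediate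
21 | carbon dioxide | O=C=O | starting material
22 | lithium [6-(ethoxymethoxy)-2-(methoxymethoxy)-3,4-dimethylphenyl](4-methylpiperazin-1-yl)methanolate (racemic) | [Li]OC(N1CCN(C)CC1)c1c(OCOCC)cc(C)c(C)c1OCOC | intermediate
23 | lithium [2-(ethoxymethoxy)-3-lithio-6-(methoxymethoxy)-4,5-dimethylphenyl](4-methylpiperazin-1-yl)methanolate (racemic) | [Li]OC(N1CCN(C)CC1)c1c(OCOCC)c([Li])c(C)c(C)c1OCOC | intermediate
24 | lithium 2-(ethoxymethoxy)-3-[(lithiooxy)(4-methylpiperazin-1-yl)methyl]-4-(methoxymethoxy)-5,6-dimethylbenzoate (racemic) | [Li]OC(N1CCN(C)CC1)c1c(OCOCC)c(C(=O)O[Li])c(C)c(C)c1OCOC | intermediate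
25 | 2-(ethoxymethoxy)-3-formyl-4-(methoxymethoxy)-5,6-dimethylbenzoic acid | OC(=O)c1c(C)c(C)c(OCOC)c(C=O)c1OCOCC | intermediate
26 | 2-(ethoxymethoxy)-3-formyl-4-(methoxymethoxy)-5,6-dimethylbenzoyl chloride | O=C(Cl)c1c(C)c(C)c(OCOC)c(C=O)c1OCOCC | intermediate
27 | methyl 4-{[2-(ethoxymethoxy)-3-formyl-4-(methoxymethoxy)-5,6-dimethylbenzoyl]oxy}-2-hydroxy-3,5,6-trimethylbenzoate | COC(=O)c1c(C)c(C)c(OC(=O)c2c(C)c(C)c(OCOC)c(C=O)c2OCOCC)c(C)c1O | intermediate
28 | pseudocyphellarin A | COC(=O)c1c(C)c(C)c(OC(=O)c2c(C)c(C)c(O)c(C=O)c2O)c(C)c1O | target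

Total step count: 10. Longest linear sequence: 7 steps (1, 2, 3, 4, 5, 9, 10). The ring A branch (1, 2, 6, 7, 8, 9, 10) is equally long.

Steps most likely to fail

Step 4. The second deprotonation may stall, or it may drift to a methyl group, or the hindered aryllithium may add twice to the chloroformate. Fallback: setting out from 7, only the first lithiation and methylation are run (n-BuLi, THF, 0 °C; MeI) and 1,3-bis(methoxymethoxy)-2,4,5-trimethylbenzene 11 is isolated. Electrophilic bromination (NBS, MeCN, 0 °C, dark) at its single ring C–H, which is para to one acetal oxygen and ortho to the other, should give 1-bromo-2,4-bis(methoxymethoxy)-3,5,6-trimethylbenzene F1. Bromine–lithium exchange (n-BuLi, THF, −78 °C) then produces the C1 lithium species without any C–H deprotonation, and the quench with methyl chloroformate comes back to the route at 13.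

Step 8. Masking of the doubly ortho-substituted aldehyde may be incomplete, so that s-BuLi adds to the carbonyl group, or ring metalation of the amino alkoxide may be slow. Fallback: setting out from 20, reduction with NaBH4 (MeOH, 0 °C) gives [6-(ethoxymethoxy)-2-(methoxymethoxy)-3,4-dimethylphenyl]methanol F2. Its lithium alkoxide tolerates s-BuLi/TMEDA (2.3 equiv, THF, −78 → −40 °C), so ring lithiation beside the ethoxymethyl acetal and a CO2 quench should give 2-(ethoxymethoxy)-3-(hydroxymethyl)-4-(methoxymethoxy)-5,6-dimethylbenzoic acid F3. Oxidation of the benzylic alcohol with MnO2 (CH2Cl2, rt) comes back to the route at 25.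

Step 9. The acetal next to the acyl chloride may be lost during activation, or acyl transfer between two doubly ortho-substituted partners may be too slow. Fallback: setting out from 25, the acetals are removed first (3 M HCl aq., THF, 45 °C) to give 3-formyl-2,4-dihydroxy-5,6-dimethylbenzoic acid F4, whose two hydroxyls are tied up in hydrogen bonds to the neighbouring carbonyl groups. Carbodiimide condensation of this acid with 14 (DCC, toluene, rt) should then form the depside ester directly and comes back to the route at the target 28, so that step 10 is not needed.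

Further compounds
F1 | step 4 | 1-bromo-2,4-bis(methoxymethoxy)-3,5,6-trimethylbenzene | Brc1c(C)c(C)c(OCOC)c(C)c1OCOC
F2 | step 8 | [6-(ethoxymethoxy)-2-(methoxymethoxy)-3,4-dimethylphenyl]methanol | OCc1c(OCOCC)cc(C)c(C)c1OCOC
F3 | step 8 | 2-(ethoxymethoxy)-3-(hydroxymethyl)-4-(methoxymethoxy)-5,6-dimethylbenzoic acid | OCc1c(OCOCC)c(C(=O)O)c(C)c(C)c1OCOC
F4 | step 9 | 3-formyl-2,4-dihydroxy-5,6-dimethylbenzoic acid | O=Cc1c(O)c(C)c(C)c(C(=O)O)c1O
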